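**Retrosynthetic overview**
1. Numbering is that of the chromenone: O1, C2 (heptadecyl), C3, C4 (hydroxyl), C4a, C5 (carbonyl), C6, C7, C8, C8a; ring A is the dihydropyran, ring B the cyclohexenone. The last operations are O–Si cleavage at C4 and reductive removal of two chlorine atoms at C6, which served as the activating groups of a ketene.
2. Key disconnection: C5–C4a and C6–C7 of ring B together, back to a monocyclic 2-oxy-1,3-diene, (2S,4R)-2-heptadecyl-4-silyloxy-6-vinyl-3,4-dihydro-2H-pyran, and dichloroketene. A [2+2] cycloaddition gives a cyclobutanone, whose strain then drives ring expansion to the six-membered ring in the same flask.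
3. Enabling feature: ring B is a vinylogous ester. O1 on C8a and the C5 carbonyl stand 1,3 across C4a, so C4a is an enol-ether nucleophile for the ketene carbonyl carbon. The O1 lone pair stabilises a cation at C8a (allylic through C8=C7), which lets the C6–C8a bond of the cyclobutanone break and C6 reclose on C7.
4. The diene comes from vinylation of the enol-ether carbon next to oxygen (future C8a) of the silylated cis-dihydropyranol. This comes from Luche reduction (sets C4) of (S)-2-heptadecyl-2,3-dihydro-4H-pyran-4-one, made by cyclisation of a β-hydroxy ynone.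
5. C2 comes from Noyori hydrogenation of methyl 3-oxoicosanoate (octadecanoyl chloride plus Meldrum's acid). Ring order: ring A first (step 5), then ring B (step 9).

Key step: step 9

Remark: the target is read as (2S,4R)-2-heptadecyl-4-hydroxy-2,3,4,6,7,8-hexahydro-5H-chromen-5-one, with the C2 chain and the C4 hydroxyl cis on ring A; this corresponds to an anti-1,3-diol pattern in the open chain.

**Route**

Step 1
Reactants: 1 octadecanoyl chloride; 2 Meldrum's acid (2,2-dimethyl-1,3-dioxane-4,6-dione)
Product: 4 methyl 3-oxoicosanoate, via acyl Meldrum's acid 3 (not isolated)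
Conditions: pyridine, CH2Cl2, 0 °C → rt; then MeOH, reflux
Reagents that add atoms: methanol (CO)
Why: C-acylation of Meldrum's acid followed by methanolysis with loss of acetone and CO2 (Oikawa–Yonemitsu β-keto ester synthesis) should give the β-keto ester directly from the acid chloride.

Step 2
Reactants: 4 methyl 3-oxoicosanoate
Product: 5 methyl (S)-3-hydroxyicosanoate
Conditions: H2 (50 atm), RuCl2[(S)-BINAP] (0.5 mol%), MeOH, 50 °C
Reagents that add atoms: none
Why: Noyori asymmetric hydrogenation of a β-keto ester; the (S)-BINAP ligand should deliver hydrogen to the ketone face that gives the (S)-carbinol, which becomes C2 of the target.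

Step 3
Reactants: 5 methyl (S)-3-hydroxyicosanoate
Product: 6 (S)-3-hydroxy-N-methoxy-N-methylicosanamide
Conditions: MeNH(OMe)·HCl, i-PrMgCl, THF, −20 → 0 °C
Reagents that add atoms: N,O-dimethylhydroxylamine hydrochloride (CNOC.Cl)
Why: Aminolysis of the ester by the magnesium amide (Weinreb amide formation) tolerates the free β-hydroxyl as its magnesium alkoxide and does not touch the stereocentre.

Step 4
Reactants: 6 (S)-3-hydroxy-N-methoxy-N-methylicosanamide; 7 ethynylmagnesium bromide
Product: 8 (S)-5-hydroxydocos-1-yn-3-one
Conditions: HC≡CMgBr (3.5 equiv), THF, 0 °C → rt; cold aq. NH4Cl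
Reagents that add atoms: none
Why: Weinreb ketone synthesis; the chelated tetrahedral intermediate should stop the addition of the alkynyl Grignard reagent at the ynone stage.

Step 5
Reactants: 8 (S)-5-hydroxydocos-1-yn-3-one
Product: 10 (S)-2-heptadecyl-2,3-dihydro-4H-pyran-4-one, via diethylamino enone 9 (not isolated)
Conditions: Et2NH, CH2Cl2, rt; then TFA, CH2Cl2, 0 °C → rt
Reagents that add atoms: none
Why: Conjugate addition of the amine to the terminal ynone gives a vinylogous amide, and acid then drives 6-exo attack of the hydroxyl on the iminium carbon and loss of diethylamine (addition–elimination), which closes ring A as the dihydropyranone without touching C2.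

Step 6
Reactants: 10 (S)-2-heptadecyl-2,3-dihydro-4H-pyran-4-one
Product: 11 (2S,4R)-2-heptadecyl-3,4-dihydro-2H-pyran-4-ol
Conditions: NaBH4, CeCl3·7H2O, MeOH, −78 °C
Reagents that add atoms: none
Why: Luche 1,2-reduction; hydride should add axially to the half-chair that carries the C2 chain equatorially, giving the pseudo-equatorial alcohol cis to the chain and so setting C4 as (R).

Step 7
Reactants: 11 (2S,4R)-2-heptadecyl-3,4-dihydro-2H-pyran-4-ol
Product: 12 triisopropyl{[(2S,4R)-2-heptadecyl-3,4-dihydro-2H-pyran-4-yl]oxy}silane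
Conditions: TIPSCl, imidazole, DMF, rt → 40 °C
Reagents that add atoms: triisopropylsilyl chloride (CC(C)[Si](Cl)(C(C)C)C(C)C)
Why: Standard silylation under non-acidic conditions; the triisopropylsilyl ether survives tert-butyllithium, unlike silyl ethers with Si–CH3 groups, and later shields one face of the enol ether.

Step 8
Reactants: 12 triisopropyl{[(2S,4R)-2-heptadecyl-3,4-dihydro-2H-pyran-4-yl]oxy}silane; 13 vinyl bromide
Product: 16 triisopropyl{[(2S,4R)-2-heptadecyl-6-vinyl-3,4-dihydro-2H-pyran-4-yl]oxy}silane, via 6-lithio dihydropyran 14 (not isolated), via 6-chlorozincio dihydropyran 15 (not isolated)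
Conditions: t-BuLi, THF, −78 → 0 °C; ZnCl2, THF, 0 °C; vinyl bromide, Pd(PPh3)4 (5 mol%), THF, rt
Reagents that add atoms: none
Why: Deprotonation of the vinylic C–H next to the ring oxygen (as for silyl-protected glycals), transmetalation to zinc and Negishi coupling with vinyl bromide should give the 2-oxy-1,3-diene without touching a stereocentre.

Step 9
Reactants: 16 triisopropyl{[(2S,4R)-2-heptadecyl-6-vinyl-3,4-dihydro-2H-pyran-4-yl]oxy}silane; 17 trichloroacetyl chloride
Product: 20 (2S,4R,4aS)-6,6-dichloro-2-heptadecyl-4-(triisopropylsilyloxy)-2,3,4,4a,6,7-hexahydro-5H-chromen-5-one, via dichloroketene 18 (not isolated), via dichlorocyclobutanone 19 (not isolated)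
Conditions: Cl3CCOCl (1.2 equiv, slow addition), Zn–Cu couple, Et2O, 0 °C → rt; then PhMe, 60 °C
Reagents that add atoms: none
Why: Proposed new method: dichloroketene 18, made in the flask by zinc dechlorination of 17, is attacked at its carbonyl carbon by the nucleophilic enol-ether carbon C4a of the 2-oxy-diene and closes at C8a to the cis-fused 2,2-dichloro-3-alkoxy-3-vinylcyclobutanone 19 (bond C5–C4a), as in the known [2+2] cycloadditions of dichloroketene with glycals and other enol ethers. The C6–C8a bond of 19 is a push–pull bond (O1 donor on C8a, dichloroenolate acceptor at C6) in a strained ring, so the ZnCl2 formed in the flask should ionise it on warming to a zwitterion whose cation is an oxocarbenium ion delocalised through C8 to C7, and the enolate carbon C6 then recloses on C7 (bond C6–C7), a net 1,3-shift that trades the four-membered ring for ring B and is driven by release of the cyclobutanone strain. The closest known reaction types are the Lewis-acid opening of 3-alkoxycyclobutanones to 1,4-zwitterions that are trapped in formal [4+2] reactions and the vinylcyclobutane-to-cyclohexene rearrangement; running the sequence as one operation on a vinyl enol ether is the new part. Modes of closure: the transient four-membered ring by [2+2] cycloaddition, ring B by 6-endo attack of the enolate carbon on the terminus of the allyl cation. The only new stereocentre, C4a, is set by approach of the ketene anti to the C4 silyloxy group (hydrogen cis to it) and is erased in step 10, while C2 and C4 are not touched. The step needs site selectivity for the enol-ether double bond over the vinyl group, which the oxygen-raised HOMO coefficient at C4a secures, C- over O-closure of the zwitterion, which is self-correcting because the O-closed 2-dichloromethylene-3,6-dihydro-2H-pyran can return to 19 by Claisen rearrangement while ring B is the thermodynamic sink, and no second cycloaddition to the enol ether of the product, which is secured by using up the ketene at 0 °C before warming starts the ring expansion.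

Step 10
Reactants: 20 (2S,4R,4aS)-6,6-dichloro-2-heptadecyl-4-(triisopropylsilyloxy)-2,3,4,4a,6,7-hexahydro-5H-chromen-5-one
Product: 22 (2S,4R)-2-heptadecyl-4-(triisopropylsilyloxy)-2,3,4,6,7,8-hexahydro-5H-chromen-5-one, via nonconjugated dechlorinated ketone 21 (not isolated)
Conditions: Zn dust, AcOH, TMEDA, THF, 0 °C → rt; then Et3N, CH2Cl2, rt
Reagents that add atoms: none
Why: Zinc should reduce both α-C–Cl bonds through zinc enolates (the standard dechlorination of dichloroketene adducts), and the β,γ-unsaturated 3-alkoxy ketone then moves its double bond into conjugation (acid- or base-mediated isomerisation) to the much more stable vinylogous ester, which removes the C4a stereocentre.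

Step 11
Reactants: 22 (2S,4R)-2-heptadecyl-4-(triisopropylsilyloxy)-2,3,4,6,7,8-hexahydro-5H-chromen-5-one
Product: 23 (2S,4R)-2-heptadecyl-4-hydroxy-2,3,4,6,7,8-hexahydro-5H-chromen-5-one
Conditions: TBAF, AcOH, THF, 0 °C → rt
Reagents that add atoms: none
Why: Fluoride-mediated desilylation under buffered, near-neutral conditions should free the C4 hydroxyl without ionising this vinylogously activated carbinol, so the cis configuration is kept.

**Compound list**
1 | octadecanoyl chloride | CCCCCCCCCCCCCCCCCC(Cl)=O | starting material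
2 | Meldrum's acid (2,2-dimethyl-1,3-dioxane-4,6-dione) | CC1(C)OC(=O)CC(=O)O1 | starting material
3 | 5-(1-hydroxyoctadecylidene)-2,2-dimethyl-1,3-dioxane-4,6-dione (acyl Meldrum's acid, formed in the flask) | CCCCCCCCCCCCCCCCCC(O)=C1C(=O)OC(C)(C)OC1=O | intermediate
4 | methyl 3-oxoicosanoate | CCCCCCCCCCCCCCCCCC(=O)CC(=O)OC | intermediate
5 | methyl (S)-3-hydroxyicosanoate | CCCCCCCCCCCCCCCCC[C@H](O)CC(=O)OC | intermediate
6 | (S)-3-hydroxy-N-methoxy-N-methylicosanamide | CCCCCCCCCCCCCCCCC[C@H](O)CC(=O)N(C)OC | intermediate
7 | ethynylmagnesium bromide | C#C[Mg]Br | starting material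
8 | (S)-5-hydroxydocos-1-yn-3-one | CCCCCCCCCCCCCCCCC[C@H](O)CC(=O)C#C | intermediate
9 | (S,E)-1-(diethylamino)-5-hydroxydocos-1-en-3-one (formed in the flask) | CCCCCCCCCCCCCCCCC[C@H](O)CC(=O)/C=C/N(CC)CC | intermediate
10 | (S)-2-heptadecyl-2,3-dihydro-4H-pyran-4-one | CCCCCCCCCCCCCCCCC[C@H]1CC(=O)C=CO1 | intermediate
11 | (2S,4R)-2-heptadecyl-3,4-dihydro-2H-pyran-4-ol (2,4-cis) | CCCCCCCCCCCCCCCCC[C@H]1C[C@@H](O)C=CO1 | intermediate
12 | triisopropyl{[(2S,4R)-2-heptadecyl-3,4-dihydro-2H-pyran-4-yl]oxy}silane | CCCCCCCCCCCCCCCCC[C@H]1C[C@@H](O[Si](C(C)C)(C(C)C)C(C)C)C=CO1 | intermediate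
13 | vinyl bromide | C=CBr | starting material
14 | 6-lithio derivative of 12 (lithium on the enol-ether carbon next to oxygen, formed in the flask) | CCCCCCCCCCCCCCCCC[C@H]1C[C@@H](O[Si](C(C)C)(C(C)C)C(C)C)C=C([Li])O1 | intermediate
15 | 6-chlorozincio derivative of 12 (formed in the flask) | CCCCCCCCCCCCCCCCC[C@H]1C[C@@H](O[Si](C(C)C)(C(C)C)C(C)C)C=C([Zn]Cl)O1 | intermediate
16 | triisopropyl{[(2S,4R)-2-heptadecyl-6-vinyl-3,4-dihydro-2H-pyran-4-yl]oxy}silane | CCCCCCCCCCCCCCCCC[C@H]1C[C@@H](O[Si](C(C)C)(C(C)C)C(C)C)C=C(C=C)O1 | intermediate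
17 | trichloroacetyl chloride | ClC(Cl)(Cl)C(Cl)=O | starting material
18 | dichloroketene (formed in the flask) | ClC(Cl)=C=O | intermediate
19 | (1R,3S,5R,6S)-8,8-dichloro-3-heptadecyl-5-(triisopropylsilyloxy)-1-vinyl-2-oxabicyclo[4.2.0]octan-7-one (cis-fused, cyclobutanone anti to the silyloxy group, formed in the flask) | CCCCCCCCCCCCCCCCC[C@H]1C[C@@H](O[Si](C(C)C)(C(C)C)C(C)C)[C@@H]2C(=O)C(Cl)(Cl)[C@]2(C=C)O1 | intermediate
20 | (2S,4R,4aS)-6,6-dichloro-2-heptadecyl-4-(triisopropylsilyloxy)-2,3,4,4a,6,7-hexahydro-5H-chromen-5-one (C4a–H cis to the silyloxy group, C8=C8a enol ether) | CCCCCCCCCCCCCCCCC[C@H]1C[C@@H](O[Si](C(C)C)(C(C)C)C(C)C)[C@@H]2C(=O)C(Cl)(Cl)CC=C2O1 | intermediate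
21 | (2S,4R,4aS)-2-heptadecyl-4-(triisopropylsilyloxy)-2,3,4,4a,6,7-hexahydro-5H-chromen-5-one (formed in the flask) | CCCCCCCCCCCCCCCCC[C@H]1C[C@@H](O[Si](C(C)C)(C(C)C)C(C)C)[C@@H]2C(=O)CCC=C2O1 | intermediate
22 | (2S,4R)-2-heptadecyl-4-(triisopropylsilyloxy)-2,3,4,6,7,8-hexahydro-5H-chromen-5-one | CCCCCCCCCCCCCCCCC[C@H]1C[C@@H](O[Si](C(C)C)(C(C)C)C(C)C)C2=C(CCCC2=O)O1 | intermediate
23 | (2S,4R)-2-heptadecyl-4-hydroxy-2,3,4,6,7,8-hexahydro-5H-chromen-5-one | CCCCCCCCCCCCCCCCC[C@H]1C[C@@H](O)C2=C(CCCC2=O)O1 | target

**Step count and risks**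

Total step count: 11. Longest linear sequence: 11 steps (1 → 23).

Steps most likely to fail:

Step 9 (key step). The cyclobutanone may fail to open to the six-membered ring before the ZnCl2 ionises the allylic silyl ether of the diene or the enol ether of the product, or a second ketene may add to the product. The fallback makes the same two bonds one after the other with known reactions. It sets out from diene 16: C-acylation of the enol-ether carbon with trichloroacetyl chloride and pyridine (Friedel–Crafts-type acylation of enol ethers) would give the trichloroacetyl diene F1. Zinc in acetic acid would reduce the trichloromethyl ketone to the methyl ketone F2. TBSOTf and Et3N would give the 2-silyloxy triene F3, whose central double bond is held cis by ring A, so that thermal 6π-electrocyclisation (toluene, 110 °C) would give the silyl dienol ether F4. Buffered fluoride at low temperature (TBAF, AcOH, THF, −78 °C) would cleave only the silyl enol ether, with protonation at C8, and the fallback comes back to the route at 22.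

Step 10. The C4 silyloxy group may be lost by β-elimination from the dienolate or by ionisation in acetic acid, the double bond may migrate incompletely, or the ketone may be over-reduced. The fallback changes the order and the mechanism of C–Cl cleavage. It sets out from 20: the double bond would be moved first, at the dichloro stage where the C4a hydrogen is much more acidic and a trace of Et3N at −20 °C should be enough, to give the conjugated dichloro vinylogous ester F5. Both chlorine atoms would then be removed by a radical chain under neutral conditions (Bu3SnH, AIBN, benzene, 80 °C), and the fallback comes back to the route at 22.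

Step 8. Metalation at the enol-ether carbon may be incomplete or unselective (competing allylic deprotonation at C4, silyl migration), or the coupling may be slow. The fallback avoids metalation of the enol ether by installing the vinyl group at the pyranone stage. It sets out from pyranone 10: copper-catalysed conjugate addition of vinylmagnesium bromide in the presence of TMSCl (CuI cat., THF, −78 °C) would give the trans silyl enol ether F6. Saegusa–Ito dehydrosilylation (Pd(OAc)2, MeCN, rt) would restore the ring double bond and give the vinyl pyranone F7. Luche reduction would give the cis dienol F8, and silylation with TIPSCl and imidazole would bring the fallback back to the route at 16.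

**Further compounds**
F1 | step 9 | 2,2,2-trichloro-1-[(2S,4R)-2-heptadecyl-4-(triisopropylsilyloxy)-6-vinyl-3,4-dihydro-2H-pyran-5-yl]ethan-1-one | CCCCCCCCCCCCCCCCC[C@H]1C[C@@H](O[Si](C(C)C)(C(C)C)C(C)C)C(C(=O)C(Cl)(Cl)Cl)=C(C=C)O1
F2 | step 9 | 1-[(2S,4R)-2-heptadecyl-4-(triisopropylsilyloxy)-6-vinyl-3,4-dihydro-2H-pyran-5-yl]ethan-1-one | CCCCCCCCCCCCCCCCC[C@H]1C[C@@H](O[Si](C(C)C)(C(C)C)C(C)C)C(C(C)=O)=C(C=C)O1
F3 | step 9 | tert-butyl({1-[(2S,4R)-2-heptadecyl-4-(triisopropylsilyloxy)-6-vinyl-3,4-dihydro-2H-pyran-5-yl]vinyl}oxy)dimethylsilane | CCCCCCCCCCCCCCCCC[C@H]1C[C@@H](O[Si](C(C)C)(C(C)C)C(C)C)C(C(=C)O[Si](C)(C)C(C)(C)C)=C(C=C)O1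
F4 | step 9 | (2S,4R)-5-(tert-butyldimethylsilyloxy)-2-heptadecyl-4-(triisopropylsilyloxy)-3,4,6,7-tetrahydro-2H-chromene | CCCCCCCCCCCCCCCCC[C@H]1C[C@@H](O[Si](C(C)C)(C(C)C)C(C)C)C2=C(O[Si](C)(C)C(C)(C)C)CCC=C2O1
F5 | step 10 | (2S,4R)-6,6-dichloro-2-heptadecyl-4-(triisopropylsilyloxy)-2,3,4,6,7,8-hexahydro-5H-chromen-5-one | CCCCCCCCCCCCCCCCC[C@H]1C[C@@H](O[Si](C(C)C)(C(C)C)C(C)C)C2=C(CCC(Cl)(Cl)C2=O)O1
F6 | step 8 | {[(2S,6S)-2-heptadecyl-6-vinyl-3,6-dihydro-2H-pyran-4-yl]oxy}trimethylsilane (2,6-trans) | CCCCCCCCCCCCCCCCC[C@H]1CC(O[Si](C)(C)C)=C[C@H](C=C)O1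
F7 | step 8 | (S)-2-heptadecyl-6-vinyl-2,3-dihydro-4H-pyran-4-one | CCCCCCCCCCCCCCCCC[C@H]1CC(=O)C=C(C=C)O1
F8 | step 8 | (2S,4R)-2-heptadecyl-6-vinyl-3,4-dihydro-2H-pyran-4-ol | CCCCCCCCCCCCCCCCC[C@H]1C[C@@H](O)C=C(C=C)O1
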